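**Retrosynthetic overview**

1. Numbering: the ten-membered carbocycle is C1 (furanone enol-ether carbon), C2 (=CH), C3 (C=O), C4 (quaternary, methyl C15), C5 (CH2), C6 (lactone O), C7, C8 (ester O), C9 (OH), C10 (=C14H2); the lactone carbons are C11–C13. The feature used is that the furanone oxygen bridges C1 and C4 of this carbocycle (an 11-oxabicyclo[6.2.1]undecane), with C4 lying between the C3 carbonyl and the C5–C6–C7 unit.
2. Late stage: methacrylate on O8, C10=C14 by elimination of a C14 pivalate, C1=C2 by Saegusa–Ito oxidation. The trans α-methylene lactone is built on a Z-C6=C7 alkene by epoxidation and a phosphonoacetate tether on O9 (epoxide opening at C7, δ→γ translactonization, olefination with formaldehyde).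
3. Key disconnection: the C4–O bond together with C4–C5. A keto-carbenoid at C4 is captured by the oxygen of a 2-vinyltetrahydropyran (O, C1, C10, C9, C8, C7); this ring is temporary, and its O–C7 bond is cleaved in the [2,3] shift of the oxonium ylide (three-carbon ring expansion).
4. The tetrahydropyran comes from a furyl carbinol (asymmetric transfer hydrogenation) by Achmatowicz rearrangement, Kishi reduction and dihydroxylation.
5. Ring order: tetrahydropyran (temporary) → furanone ring and ten-membered carbocycle together (key step) → transient δ-lactone → γ-lactone.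

Key step: step 15

Remark: the configuration at C10 in compounds 11–27 is drawn as expected for hydroboration anti to the axial O9 silyl ether; this centre becomes trigonal in step 21, so either epimer would serve.

**Route**

Step 1
Reactants: 1 methyl 5-bromofuran-2-carboxylate
Product: 2 methyl 5-[(trimethylsilyl)ethynyl]furan-2-carboxylate
Conditions: HC≡CSiMe3, PdCl2(PPh3)2 (2 mol %), CuI (4 mol %), Et3N, THF, rt
Reagents that add atoms: ethynyltrimethylsilane C#C[Si](C)(C)C
Why: Sonogashira coupling of an electron-poor 2-bromofuran is routine, and the silylalkyne is a vinyl group (C6=C5) masked against the oxidations and the hydroboration ahead.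

Step 2
Reactants: 2 methyl 5-[(trimethylsilyl)ethynyl]furan-2-carboxylate
Product: 3 methyl 3-oxo-3-{5-[(trimethylsilyl)ethynyl]furan-2-yl}propanoate
Conditions: MeOAc, LiN(iPr)2 (2.2 equiv), THF, −78 °C; then 2, −78 → −30 °C; aq. NH4Cl
Reagents that add atoms: methyl acetate CC(=O)OC
Why: Crossed Claisen condensation of the non-enolisable furoate with the lithium enolate of methyl acetate should give the β-keto ester (C1–C3), the second equivalent of base holding the product as its enolate.

Step 3
Reactants: 3 methyl 3-oxo-3-{5-[(trimethylsilyl)ethynyl]furan-2-yl}propanoate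
Product: 4 methyl (3S)-3-hydroxy-3-{5-[(trimethylsilyl)ethynyl]furan-2-yl}propanoate
Conditions: RuCl[(S,S)-TsDPEN](p-cymene) (1 mol %), HCO2H/Et3N, DMF, rt
Reagents that add atoms: none
Why: Noyori asymmetric transfer hydrogenation of a heteroaryl β-keto ester; the (S,S) catalyst should give the (S) carbinol, which fixes C1 and, through the key step, C4.

Step 4
Reactants: 4 methyl (3S)-3-hydroxy-3-{5-[(trimethylsilyl)ethynyl]furan-2-yl}propanoate
Product: 5 methyl 2-{(2S)-6-hydroxy-3-oxo-6-[(trimethylsilyl)ethynyl]-3,6-dihydro-2H-pyran-2-yl}acetate (hemiketal, both C6 epimers)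
Conditions: NBS, NaHCO3, NaOAc, THF/H2O, 0 °C
Reagents that add atoms: water O
Why: Achmatowicz rearrangement: oxidative opening of the furfuryl alcohol to the ene-dione and closure of the carbinol oxygen onto the alkynyl ketone should give the pyranone, with C1 untouched and the ketone at the future C10.

Step 5
Reactants: 5 hemiketal pyranone
Product: 6 methyl 2-{(2S)-3-oxo-6-[(trimethylsilyl)ethynyl]-3,6-dihydro-2H-pyran-2-yl}acetate (2,6-cis)
Conditions: Et3SiH, CF3CO2H, CH2Cl2, −40 °C
Reagents that add atoms: none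
Why: Kishi-type ionic reduction: the alkynyl-stabilised oxocarbenium ion takes hydride axially, which should place the alkynyl group cis to the C1 side chain and so set C7.

Step 6
Reactants: 6 cis-2,6-disubstituted pyranone
Product: 7 methyl 2-{4,5-dihydroxy-3-oxo-6-[(trimethylsilyl)ethynyl]oxan-2-yl}acetate (2,6-cis; 4,5-cis-diol trans to both carbon substituents)
Conditions: K2OsO2(OH)4 (2 mol %), NMO, citric acid, t-BuOH/H2O, rt
Reagents that add atoms: N-methylmorpholine N-oxide C[N+]1([O-])CCOCC1; water O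
Why: Upjohn-type osmium dihydroxylation of the enone from the face opposite the two cis ring substituents should set C8 and C9 as a cis diol.

Step 7
Reactants: 7 keto diol
Product: 8 5-O-(4-methoxybenzyl) ether of 7 (PMB on O8, the equatorial oxygen next to C7; O9–H free)
Conditions: PMBCl, Ag2O, Ph2BOCH2CH2NH2 (10 mol %), MeCN, 40 °C
Reagents that add atoms: 4-methoxybenzyl chloride COc1ccc(CCl)cc1
Why: Borinic-acid-catalysed regioselective alkylation of a cis-1,2-diol: the catalyst binds the diol and the equatorial oxygen O8 is alkylated, while the pseudo-axial O9, hydrogen-bonded to the ketone, stays free.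

Step 8
Reactants: 8 O8-PMB keto alcohol
Product: 9 4-O-tert-butyldimethylsilyl ether of 8 (TBS on O9)
Conditions: TBSOTf, 2,6-lutidine, CH2Cl2, −78 → 0 °C
Reagents that add atoms: tert-butyldimethylsilyl triflate CC(C)(C)[Si](C)(C)OS(=O)(=O)C(F)(F)F
Why: Silylation of the remaining secondary hydroxyl with the silyl triflate; a TBS ether at O9 is a poor donor towards the later carbenoid.

Step 9
Reactants: 9 α-silyloxy ketone
Product: 10 methyl 2-{4-(TBSO)-5-(PMBO)-3-methylidene-6-[(trimethylsilyl)ethynyl]oxan-2-yl}acetate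
Conditions: Cp2TiMe2, toluene, 65 °C, dark
Reagents that add atoms: dimethyltitanocene C[Ti](C)(C1C=CC=C1)C1C=CC=C1
Why: Petasis methylenation with a non-basic titanium methylidene should convert the hindered ketone without β-elimination of O8 or epimerisation, and it reacts with the ketone before the ester.

Step 10
Reactants: 10 exocyclic alkene
Product: 12 methyl 2-{4-(TBSO)-3-(hydroxymethyl)-5-(PMBO)-6-[(trimethylsilyl)ethynyl]oxan-2-yl}acetate (CH2OH cis to O9), via B-alkyl-9-BBN adduct 11 (not isolated)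
Conditions: 9-BBN, THF, 0 → 40 °C; then aq. NaOH, H2O2, 0 °C
Reagents that add atoms: hydrogen peroxide OO
Why: Hydroboration–oxidation of the 1,1-disubstituted alkene (silylalkyne and ester are much slower towards 9-BBN) with hydrogen delivered to C10 anti to the axial O9 silyl ether; the alkene is masked here because a γ,δ-alkene would be cyclopropanated by the carbenoid of step 15.

Step 11
Reactants: 12 primary alcohol
Product: 13 pivalate of 12 (C14–OPiv)
Conditions: PivCl, pyridine, DMAP (cat.), CH2Cl2, 0 °C → rt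
Reagents that add atoms: pivaloyl chloride CC(C)(C)C(=O)Cl
Why: Acylation of the primary alcohol; the pivalate survives the steps ahead and later serves as the leaving group for C10=C14.

Step 12
Reactants: 13 pivalate methyl ester
Product: 14 2-{4-(TBSO)-6-ethynyl-5-(PMBO)-3-(pivaloyloxymethyl)oxan-2-yl}acetic acid
Conditions: LiOH·H2O, THF/MeOH/H2O, 0 °C → rt; then aq. HCl to pH 3
Reagents that add atoms: lithium hydroxide [Li+].[OH-]
Why: Saponification of the methyl ester with concurrent protodesilylation of the alkynylsilane by hydroxide/methoxide; the hindered pivalate and the silyl ether should survive.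

Step 13
Reactants: 14 alkynyl acid
Product: 15 2-{4-(TBSO)-6-ethenyl-5-(PMBO)-3-(pivaloyloxymethyl)oxan-2-yl}acetic acid
Conditions: H2 (1 atm), Pd/CaCO3 poisoned with Pb(OAc)2, quinoline, EtOAc, rt
Reagents that add atoms: none
Why: Lindlar semihydrogenation of the terminal alkyne to the vinyl group (C6=C5), stopped at the alkene by the poisoned catalyst.

Step 14
Reactants: 15 vinyl acid
Product: 17 3-diazo-1-{4-(TBSO)-6-ethenyl-5-(PMBO)-3-(pivaloyloxymethyl)oxan-2-yl}butan-2-one, via mixed isobutyl carbonic anhydride 16 (not isolated)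
Conditions: i-BuOCOCl, Et3N, THF, −20 °C; then CH3CHN2 (excess, Et2O), −20 → 0 °C
Reagents that add atoms: diazoethane CC=[N+]=[N-]
Why: Acylation of diazoethane by the mixed anhydride (Arndt–Eistert-type diazoketone synthesis) should give the α-methyl diazoketone that carries C4 and C15.

Step 15
Reactants: 17 diazoketone
Product: 19 (Z)-bicyclic ketone: 11-oxabicyclo[6.2.1]undec-3-en-10-one with 1-methyl (C4), 5-OPMB (C8), 6-OTBS (C9) and 7-CH2OPiv (C10) groups, via bicyclic oxonium ylide 18 (not isolated)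
Conditions: Cu(hfacac)2 (hfacac = CF3COCHCOCF3; 5 mol %), CH2Cl2, reflux, slow addition of 17
Reagents that add atoms: none
Why: The copper carbenoid at C4 is attacked by the ring oxygen, whose lone pair is 1,5 to it; this forms the C4–O bond and closes the five-membered furan-3-one ring as oxonium ylide 18. The ylide then undergoes a [2,3]-sigmatropic shift through a five-membered envelope transition state in which C4 bonds to the vinyl terminus C5 and the O–C7 bond of the tetrahydropyran breaks, so the ten-membered carbocycle is closed by a three-carbon ring expansion. The closest known reaction type is the copper- or rhodium-catalysed oxonium ylide formation/[2,3] rearrangement of 2-vinyltetrahydropyranyl diazoketones to 11-oxabicyclo[6.2.1]undecenones. The new quaternary centre C4 is controlled by C1: both stay bonded to the same oxygen, so C5 must end cis to C10 on the furanone ring, which gives the required (S) configuration. The Z geometry of C6=C7 should follow the behaviour of cis-2,6-disubstituted tetrahydropyrans with Cu(hfacac)2. The step needs ylide formation to beat 1,2-hydride shift of the methyl-substituted carbenoid, 1,5 C–H insertion and cyclopropanation; this is secured by five-ring capture at the adjacent ether oxygen, by the absence of any other alkene within reach (C10 carries CH2OPiv, not the methylene), and by the poorly donating silyl, benzyl and acyl oxygens.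

Step 16
Reactants: 19 bicyclic ketone
Product: 20 C9 alcohol (19 without the TBS group)
Conditions: HF·pyridine, pyridine, THF, 0 °C → rt
Reagents that add atoms: none
Why: Fluoride cleavage of the secondary TBS ether under buffered, non-basic conditions that should spare the β-alkoxy ketone, the PMB ether and the pivalate.

Step 17
Reactants: 20 C9 alcohol
Product: 21 C9 (diethoxyphosphoryl)acetate
Conditions: (EtO)2P(O)CH2CO2H, EDC·HCl, DMAP (cat.), CH2Cl2, 0 °C → rt
Reagents that add atoms: diethylphosphonoacetic acid CCOP(=O)(CC(=O)O)OCC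
Why: Steglich-type carbodiimide esterification installs on O9 the tether that will deliver C11 and C12 to C7.

Step 18
Reactants: 21 phosphonoacetate
Product: 22 cis-6,7-epoxide of 21 (epoxide oxygen syn to O8)
Conditions: dimethyldioxirane (acetone solution), CH2Cl2, −20 → 0 °C
Reagents that add atoms: dimethyldioxirane CC1(C)OO1
Why: Epoxidation with a neutral dioxirane (no Baeyer–Villiger reaction at C3); attack on the outer face of the Z-alkene, anti to ring carbon C9 in the conformer that keeps H8 in the alkene plane (allylic 1,3-strain), should place the oxygen syn to O8.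

Step 19
Reactants: 22 epoxy phosphonoacetate
Product: 25 trans-fused α-methylene-γ-lactone with free C9–OH (O8-PMB; C14-OPiv; C3 ketone), via δ-lactone phosphonate 23 (not isolated), via γ-lactone phosphonate 24 (not isolated)
Conditions: LiCl, DBU, MeCN, 0 → 40 °C; then (CH2O)n, rt
Reagents that add atoms: formaldehyde C=O
Why: The lithium-chelated phosphonoacetate carbanion opens the epoxide at C7 by intramolecular SN2 attack (6-exo-tet, inversion at C7, C6–O retained), the C6 alkoxide translactonizes the bridged δ-lactone 23 to the trans-fused γ-lactone 24 and frees O9, and Horner–Wadsworth–Emmons olefination with formaldehyde gives the methylene; the tether fixes C11 syn to O9 and anti opening of the cis-epoxide fixes the trans ring fusion (sets C6 and C7).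

Step 20
Reactants: 25 keto lactone alcohol
Product: 27 3(2H)-furanone (C1=C2) with O9-TES (O8-PMB and C14-OPiv retained), via bis-silylated enol ether 26 (not isolated)
Conditions: TESOTf, Et3N, CH2Cl2, −78 → 0 °C; then Pd(OAc)2, MeCN, rt
Reagents that add atoms: triethylsilyl triflate CC[Si](CC)(CC)OS(=O)(=O)C(F)(F)F
Why: Saegusa–Ito oxidation: enolization can only go towards C2 because C4 is quaternary, Pd(OAc)2 dehydrogenates the silyl enol ether to the furanone, and the same silylation protects O9.

Step 21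
Reactants: 27 furanone pivalate
Product: 28 cross-conjugated dienone with exocyclic C10=C14 (O8-PMB; O9-TES)
Conditions: DBU, CH2Cl2, 0 °C → rt
Reagents that add atoms: none
Why: Vinylogous E1cB elimination: C10–H is now the γ-position of the furanone, so DBU should form the extended enolate and expel pivalate to give the exocyclic alkene, the C10 stereocentre disappearing.

Step 22
Reactants: 28 PMB ether
Product: 29 C8 alcohol (O9-TES)
Conditions: DDQ, CH2Cl2/pH 7 buffer, 0 °C → rt
Reagents that add atoms: none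
Why: Oxidative cleavage of the 4-methoxybenzyl ether by DDQ, to which the silyl ether, the lactone and the electron-poor dienone should be inert.

Step 23
Reactants: 29 C8 alcohol
Product: 30 C8 methacrylate with O9-TES
Conditions: methacrylic anhydride, Et3N, DMAP, CH2Cl2, 0 °C → rt
Reagents that add atoms: methacrylic anhydride C=C(C)C(=O)OC(=O)C(C)=C
Why: DMAP-catalysed acylation of the only free hydroxyl; O9 is blocked, so no regiochemical question arises.

Step 24
Reactants: 30 silyl-protected methacrylate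
Product: 31 CNP0142847.1 (target)
Conditions: HF·pyridine, pyridine, THF, 0 °C
Reagents that add atoms: none
Why: Cleavage of the TES ether with buffered HF, which should not touch the Michael acceptors or the esters.

**Compound list**

1 | methyl 5-bromofuran-2-carboxylate | COC(=O)c1ccc(Br)o1 | starting material
2 | methyl 5-[(trimethylsilyl)ethynyl]furan-2-carboxylate | COC(=O)c1ccc(C#C[Si](C)(C)C)o1 | intermediate
3 | methyl 3-oxo-3-{5-[(trimethylsilyl)ethynyl]furan-2-yl}propanoate | COC(=O)CC(=O)c1ccc(C#C[Si](C)(C)C)o1 | intermediate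
4 | methyl (3S)-3-hydroxy-3-{5-[(trimethylsilyl)ethynyl]furan-2-yl}propanoate | COC(=O)C[C@H](O)c1ccc(C#C[Si](C)(C)C)o1 | intermediate
5 | methyl 2-{(2S)-6-hydroxy-3-oxo-6-[(trimethylsilyl)ethynyl]-3,6-dihydro-2H-pyran-2-yl}acetate (both hemiketal epimers) | COC(=O)C[C@@H]1OC(O)(C#C[Si](C)(C)C)C=CC1=O | intermediate
6 | methyl 2-{(2S)-3-oxo-6-[(trimethylsilyl)ethynyl]-3,6-dihydro-2H-pyran-2-yl}acetate (2,6-cis) | O1[C@@H](CC(=O)OC)C(=O)C=C[C@H]1C#C[Si](C)(C)C | intermediate
7 | methyl 2-{4,5-dihydroxy-3-oxo-6-[(trimethylsilyl)ethynyl]oxan-2-yl}acetate (2,6-cis; cis-diol trans to both carbon substituents) | O1[C@@H](CC(=O)OC)C(=O)[C@H](O)[C@H](O)[C@H]1C#C[Si](C)(C)C | intermediate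
8 | 5-O-(4-methoxybenzyl) ether of 7 (O8-PMB) | O1[C@@H](CC(=O)OC)C(=O)[C@H](O)[C@H](OCc2ccc(OC)cc2)[C@H]1C#C[Si](C)(C)C | intermediate
9 | 4-O-TBS ether of 8 (O9-TBS) | O1[C@@H](CC(=O)OC)C(=O)[C@H](O[Si](C)(C)C(C)(C)C)[C@H](OCc2ccc(OC)cc2)[C@H]1C#C[Si](C)(C)C | intermediate
10 | 3-methylidene oxane (C10=C14) | O1[C@@H](CC(=O)OC)C(=C)[C@H](O[Si](C)(C)C(C)(C)C)[C@H](OCc2ccc(OC)cc2)[C@H]1C#C[Si](C)(C)C | intermediate
11 | B-alkyl-9-borabicyclo[3.3.1]nonane adduct of 10 | O1[C@@H](CC(=O)OC)[C@H](CB2C3CCCC2CCC3)[C@H](O[Si](C)(C)C(C)(C)C)[C@H](OCc2ccc(OC)cc2)[C@H]1C#C[Si](C)(C)C | intermediate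
12 | 3-(hydroxymethyl) oxane (CH2OH cis to O9) | O1[C@@H](CC(=O)OC)[C@H](CO)[C@H](O[Si](C)(C)C(C)(C)C)[C@H](OCc2ccc(OC)cc2)[C@H]1C#C[Si](C)(C)C | intermediate
13 | pivalate of 12 | O1[C@@H](CC(=O)OC)[C@H](COC(=O)C(C)(C)C)[C@H](O[Si](C)(C)C(C)(C)C)[C@H](OCc2ccc(OC)cc2)[C@H]1C#C[Si](C)(C)C | intermediate
14 | 6-ethynyl oxan-2-ylacetic acid | O1[C@@H](CC(=O)O)[C@H](COC(=O)C(C)(C)C)[C@H](O[Si](C)(C)C(C)(C)C)[C@H](OCc2ccc(OC)cc2)[C@H]1C#C | intermediate
15 | 6-ethenyl oxan-2-ylacetic acid | O1[C@@H](CC(=O)O)[C@H](COC(=O)C(C)(C)C)[C@H](O[Si](C)(C)C(C)(C)C)[C@H](OCc2ccc(OC)cc2)[C@H]1C=C | intermediate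
16 | mixed isobutyl carbonic anhydride of 15 | O1[C@@H](CC(=O)OC(=O)OCC(C)C)[C@H](COC(=O)C(C)(C)C)[C@H](O[Si](C)(C)C(C)(C)C)[C@H](OCc2ccc(OC)cc2)[C@H]1C=C | intermediate
17 | 3-diazobutan-2-one attached through C1 to the oxane (key-step substrate) | O1[C@@H](CC(=O)C(C)=[N+]=[N-])[C@H](COC(=O)C(C)(C)C)[C@H](O[Si](C)(C)C(C)(C)C)[C@H](OCc2ccc(OC)cc2)[C@H]1C=C | intermediate
18 | bicyclic oxonium ylide (O bonded to C1, C4 and C7) | C[C-]1C(=O)C[C@H]2[C@H](COC(=O)C(C)(C)C)[C@H](O[Si](C)(C)C(C)(C)C)[C@H](OCc3ccc(OC)cc3)[C@@H](C=C)[O+]12 | intermediate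
19 | (Z)-11-oxabicyclo[6.2.1]undec-3-en-10-one with C4-methyl, O8-PMB, O9-TBS, C10-CH2OPiv | COc1ccc(CO[C@@H]2/C=C\C[C@]3(C)O[C@@H](CC3=O)[C@H](COC(=O)C(C)(C)C)[C@@H]2O[Si](C)(C)C(C)(C)C)cc1 | intermediate
20 | C9 alcohol | COc1ccc(CO[C@@H]2/C=C\C[C@]3(C)O[C@@H](CC3=O)[C@H](COC(=O)C(C)(C)C)[C@@H]2O)cc1 | intermediate
21 | C9 (diethoxyphosphoryl)acetate | COc1ccc(CO[C@@H]2/C=C\C[C@]3(C)O[C@@H](CC3=O)[C@H](COC(=O)C(C)(C)C)[C@@H]2OC(=O)CP(=O)(OCC)OCC)cc1 | intermediate
22 | cis-6,7-epoxide (oxygen syn to O8) | COc1ccc(CO[C@@H]2[C@H]4O[C@H]4C[C@]3(C)O[C@@H](CC3=O)[C@H](COC(=O)C(C)(C)C)[C@@H]2OC(=O)CP(=O)(OCC)OCC)cc1 | intermediate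
23 | bridged δ-lactone phosphonate (O9–C12, C11–C7; free C6–OH; C11 epimers) | COc1ccc(CO[C@@H]2[C@H]3[C@@H](O)C[C@]4(C)O[C@@H](CC4=O)[C@H](COC(=O)C(C)(C)C)[C@@H]2OC(=O)C3P(=O)(OCC)OCC)cc1 | intermediate
24 | trans-fused α-phosphono-γ-lactone (free C9–OH; C11 epimers) | COc1ccc(CO[C@@H]2[C@@H]3C(P(=O)(OCC)OCC)C(=O)O[C@H]3C[C@]4(C)O[C@@H](CC4=O)[C@H](COC(=O)C(C)(C)C)[C@@H]2O)cc1 | intermediate
25 | trans-fused α-methylene-γ-lactone, free C9–OH, C3 ketone | COc1ccc(CO[C@@H]2[C@@H]3C(=C)C(=O)O[C@H]3C[C@]4(C)O[C@@H](CC4=O)[C@H](COC(=O)C(C)(C)C)[C@@H]2O)cc1 | intermediate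
26 | C2=C3 triethylsilyl enol ether with O9-TES | COc1ccc(CO[C@@H]2[C@@H]3C(=C)C(=O)O[C@H]3C[C@]4(C)O[C@@H](C=C4O[Si](CC)(CC)CC)[C@H](COC(=O)C(C)(C)C)[C@@H]2O[Si](CC)(CC)CC)cc1 | intermediate
27 | 3(2H)-furanone with O9-TES, C14-OPiv, O8-PMB | COc1ccc(CO[C@@H]2[C@@H]3C(=C)C(=O)O[C@H]3C[C@]4(C)OC(=CC4=O)[C@H](COC(=O)C(C)(C)C)[C@@H]2O[Si](CC)(CC)CC)cc1 | intermediate
28 | dienone with C10=C14, O9-TES, O8-PMB | COc1ccc(CO[C@@H]2[C@@H]3C(=C)C(=O)O[C@H]3C[C@]4(C)OC(=CC4=O)C(=C)[C@@H]2O[Si](CC)(CC)CC)cc1 | intermediate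
29 | C8 alcohol, O9-TES | O[C@@H]1[C@@H]2C(=C)C(=O)O[C@H]2C[C@]2(C)OC(=CC2=O)C(=C)[C@@H]1O[Si](CC)(CC)CC | intermediate
30 | C8 methacrylate, O9-TES | C=C(C)C(=O)O[C@@H]1[C@@H]2C(=C)C(=O)O[C@H]2C[C@]2(C)OC(=CC2=O)C(=C)[C@@H]1O[Si](CC)(CC)CC | intermediate
31 | CNP0142847.1 | C=C(C)C(=O)O[C@@H]1[C@@H]2C(=C)C(=O)O[C@H]2C[C@]2(C)OC(=CC2=O)C(=C)[C@@H]1O | target

**Totals**

Total step count: 24. Longest linear sequence: 24 steps (the route is linear from 1).

**Steps most likely to fail**

1. Step 15. The α-methyl copper carbenoid may undergo 1,2-hydride migration to a vinyl ketone or C–H insertion faster than it is captured by the ring oxygen, and the Z/E selectivity of the rearrangement may erode. The fallback removes the β-hydrogens by using an acceptor/acceptor carbenoid and sets out from acid 15. Activation with carbonyldiimidazole and reaction with Mg(O2CCH2CO2Me)2 (Masamune–Brooks homologation) would give the methyl β-keto ester F1. Regitz diazo transfer (p-ABSA, Et3N) would give the diazo β-keto ester F2. The same ylide formation/[2,3] shift with Cu(hfacac)2 or Rh2(OAc)4, a well-established reaction of diazo keto esters, would give the bicyclic β-keto ester F3 with CO2Me on C4. LiBH4 would reduce ketone and ester to the diol F4. Selective iodination of the primary hydroxyl (I2, PPh3, imidazole) would give the iodide F5. Radical deiodination (Bu3SnH, AIBN) would give the C4-methyl alcohol F6, and Dess–Martin oxidation would return the route to 19.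

2. Step 19. Poor or reversed facial selectivity in the epoxidation of step 18 would give an epoxide whose C7–O bond the tethered carbanion cannot reach from the rear. Intermolecular olefination at the C3 ketone or incomplete translactonization could also divert material.

3. Step 21. Expulsion of pivalate from the extended enolate may be slow, so that conjugate addition of the amidine base to the α-methylene lactone competes. The fallback replaces base-mediated enolization by soft enolization and sets out from 27. TESOTf/Et3N would give the silyl dienol ether F7 (C10=C1–C2=C3–OSiEt3), in which the pivalate is allylic. Warming with a catalytic amount of TESOTf should trigger 1,6-elimination of triethylsilyl pivalate and return the route to 28.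

**Further compounds**

F1 | step 15 | methyl 4-(oxan-2-yl)-3-oxobutanoate derived from acid 15 | O1[C@@H](CC(=O)CC(=O)OC)[C@H](COC(=O)C(C)(C)C)[C@H](O[Si](C)(C)C(C)(C)C)[C@H](OCc2ccc(OC)cc2)[C@H]1C=C
F2 | step 15 | methyl 2-diazo-4-(oxan-2-yl)-3-oxobutanoate | O1[C@@H](CC(=O)C(=[N+]=[N-])C(=O)OC)[C@H](COC(=O)C(C)(C)C)[C@H](O[Si](C)(C)C(C)(C)C)[C@H](OCc2ccc(OC)cc2)[C@H]1C=C
F3 | step 15 | (Z)-bicyclic β-keto ester, CO2Me on C4 | COc1ccc(CO[C@@H]2/C=C\C[C@]3(C(=O)OC)O[C@@H](CC3=O)[C@H](COC(=O)C(C)(C)C)[C@@H]2O[Si](C)(C)C(C)(C)C)cc1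
F4 | step 15 | diol: C4-CH2OH and C3-OH (C3 epimers) | COc1ccc(CO[C@@H]2/C=C\C[C@]3(CO)O[C@@H](CC3O)[C@H](COC(=O)C(C)(C)C)[C@@H]2O[Si](C)(C)C(C)(C)C)cc1
F5 | step 15 | iodide: C4-CH2I and C3-OH | COc1ccc(CO[C@@H]2/C=C\C[C@]3(CI)O[C@@H](CC3O)[C@H](COC(=O)C(C)(C)C)[C@@H]2O[Si](C)(C)C(C)(C)C)cc1
F6 | step 15 | C4-methyl C3 alcohol | COc1ccc(CO[C@@H]2/C=C\C[C@]3(C)O[C@@H](CC3O)[C@H](COC(=O)C(C)(C)C)[C@@H]2O[Si](C)(C)C(C)(C)C)cc1
F7 | step 21 | silyl dienol ether of 27 (C10=C1, C2=C3–OSiEt3) | COc1ccc(CO[C@@H]2[C@@H]3C(=C)C(=O)O[C@H]3C[C@]4(C)OC(C=C4O[Si](CC)(CC)CC)=C(COC(=O)C(C)(C)C)[C@@H]2O[Si](CC)(CC)CC)cc1
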